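**Plan**
1. Retrosynthesis: the four O–benzyl bonds are cut first, then the flavanone C2–aryl bond, which separates an arylboronic acid carrying the whole flavone from 5-benzyloxy-7-methoxychromone.
2. In the flavone half the O1–C2 bond (oxidative closure of a chalcone) and then the C4a–C5 bond of ring A are cut, giving an open-chain 3,5,7-triketo ester. Its C6–C7 bond, the C8=C9 double bond and the diaryl ether C–O bond are cut last.
3. Enabling feature: flavone ring A carries oxygen on C5, C7 and C8a, all mutually meta, with the C4 acyl carbon on C4a between two of them. This is a 2-acylphloroglucinol, the pattern a 3,5,7-triketo ester gives on Claisen closure, with both hydroxyls free.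
4. Forward order: diaryl ether (SNAr), cinnamoyl Weinreb amide, triketo ester, flavone ring A (Claisen), flavone ring C (I2/DMSO). Flavanone rings A and C arrive ready-made as a chromone, and the C2–aryl bond is made in the penultimate step.
5. Stereochemistry: the only stereocentre, C2 of the flavanone (S), is set by palladium-catalysed asymmetric conjugate addition under a chiral pyridine–oxazoline ligand and is kept by a neutral final hydrogenolysis.

Key step: step 7

Assumption: the facial preference of the Pd(OCOCF3)2/t-BuPyOx catalyst on chromones is taken to follow that known for cyclic enones, so the (R)-ligand is assigned to the (2S)-flavanone.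

**Route**

Step 1
Reactants: 1 5-bromosalicylaldehyde
Product: 2 2-(benzyloxy)-5-bromobenzaldehyde
Conditions: BnBr, K2CO3, DMF, rt
Reagents that add atoms: benzyl bromide, BrCc1ccccc1
Why: Williamson O-alkylation of the phenoxide masks the phenol and provides the ortho-alkoxy group that directs aryl migration in the next step.

Step 2
Reactants: 2 2-(benzyloxy)-5-bromobenzaldehyde
Product: 4 2-(benzyloxy)-5-bromophenol, via 2-(benzyloxy)-5-bromophenyl formate 3 (not isolated)
Conditions: mCPBA, CH2Cl2, 0 °C to rt; then K2CO3 (cat.), MeOH, rt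
Reagents that add atoms: meta-chloroperoxybenzoic acid, O=C(OO)c1cccc(Cl)c1
Why: Baeyer–Villiger oxidation of an ortho-alkoxybenzaldehyde proceeds with aryl migration (Dakin-type) to the formate, which mild methanolysis converts to the phenol without touching the benzyl ether or the aryl bromide.

Step 3
Reactants: 4 2-(benzyloxy)-5-bromophenol; 5 4-fluorobenzaldehyde
Product: 6 4-[2-(benzyloxy)-5-bromophenoxy]benzaldehyde
Conditions: K2CO3, DMF, 120 °C
Reagents that add atoms: none
Why: Nucleophilic aromatic substitution (SNAr) of fluoride para to the formyl group by the phenoxide goes through a stabilised Meisenheimer adduct, while the unactivated aryl bromide is inert.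

Step 4
Reactants: 6 4-[2-(benzyloxy)-5-bromophenoxy]benzaldehyde; 7 diethyl {2-[methoxy(methyl)amino]-2-oxoethyl}phosphonate
Product: 8 (E)-3-{4-[2-(benzyloxy)-5-bromophenoxy]phenyl}-N-methoxy-N-methylprop-2-enamide
Conditions: NaH, THF, 0 °C to rt
Reagents that add atoms: none
Why: Horner–Wadsworth–Emmons olefination with a stabilised phosphonate anion should give the E-alkene and installs the Weinreb amide in the same operation.

Step 5
Reactants: 9 triacetic acid lactone
Product: 10 methyl 3,5-dioxohexanoate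
Conditions: Mg(OMe)2, MeOH, reflux; then cold aq. HCl
Reagents that add atoms: magnesium methoxide, C[O-].C[O-].[Mg+2]
Why: Methoxide opens the enol lactone by transesterification and the magnesium chelate of the resulting diketo ester prevents re-lactonisation and self-condensation.

Step 6
Reactants: 10 methyl 3,5-dioxohexanoate (1.5 equiv); 8 (E)-3-{4-[2-(benzyloxy)-5-bromophenoxy]phenyl}-N-methoxy-N-methylprop-2-enamide
Product: 12 methyl (E)-9-{4-[2-(benzyloxy)-5-bromophenoxy]phenyl}-3,5,7-trioxonon-8-enoate, via trilithium trianion of methyl 3,5-dioxohexanoate 11 (not isolated)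
Conditions: LiN(iPr)2 (3 equiv per 10), THF, 0 °C; then 8, −78 to −20 °C; AcOH quench at −78 °C
Reagents that add atoms: none
Why: Polyanion acylation (Harris-type polyketide chain extension) occurs at the terminal, last-formed carbanion C6 by 1,2-addition to the Weinreb amide, whose chelated tetrahedral adduct persists until the quench so that the acidic product cannot protonate unreacted trianion, and the amide base causes no bromine–lithium exchange.

Step 7
Reactants: 12 methyl (E)-9-{4-[2-(benzyloxy)-5-bromophenoxy]phenyl}-3,5,7-trioxonon-8-enoate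
Product: 13 (E)-3-{4-[2-(benzyloxy)-5-bromophenoxy]phenyl}-1-(2,4,6-trihydroxyphenyl)prop-2-en-1-one
Conditions: Mg(OMe)2 (excess), MeOH, rt to 50 °C; then cold 1 M HCl
Reagents that add atoms: none
Why: Mg(OMe)2 turns 12 into a magnesium-chelated polyenolate whose carbanionic C6, flanked by the C5 and C7 carbonyls, adds to the C1 ester carbonyl; loss of methoxide and tautomerisation to the aromatic triol make the closure irreversible. The closest known reaction is the Mg(OMe)2-mediated Claisen (Dieckmann-type) cyclisation of 3,5,7-triketo esters to 2-acylphloroglucinols, the laboratory counterpart of chalcone synthase. The one ring formed, flavone ring A, closes in a 6-exo-trig mode through the C6–C1 bond, which becomes the C4a–C5 bond of the flavone. No stereocentre is created and the E double bond is not involved. The step needs Claisen closure (C6 onto C1) to win over aldol closure (C2 onto the C7 ketone) and over lactonisation to a 2-pyranone. This is secured by the magnesium chelate, which ties up the C3, C5 and C7 oxygens and presents C6 to the ester, by the low electrophilicity of the cross-conjugated C7 enone carbonyl, and by the methoxide medium, which reopens any pyranone as it opens 9 in step 5.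

Step 8
Reactants: 13 (E)-3-{4-[2-(benzyloxy)-5-bromophenoxy]phenyl}-1-(2,4,6-trihydroxyphenyl)prop-2-en-1-one
Product: 15 2-{4-[2-(benzyloxy)-5-bromophenoxy]phenyl}-5,7-dihydroxy-4H-chromen-4-one, via racemic 5,7-dihydroxyflavanone 14 (not isolated)
Conditions: I2 (cat.), DMSO, 120 °C
Reagents that add atoms: none
Why: Iodine–DMSO oxidative cyclisation of a 2'-hydroxychalcone proceeds by 6-endo-trig oxa-Michael closure to the flavanone, alpha-iodination and loss of HI, with DMSO reoxidising iodide, so any flavanone already formed in step 7 converges on the same flavone.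

Step 9
Reactants: 15 2-{4-[2-(benzyloxy)-5-bromophenoxy]phenyl}-5,7-dihydroxy-4H-chromen-4-one
Product: 16 5,7-bis(benzyloxy)-2-{4-[2-(benzyloxy)-5-bromophenoxy]phenyl}-4H-chromen-4-one
Conditions: BnBr (excess), K2CO3, DMF, 80 °C
Reagents that add atoms: benzyl bromide, BrCc1ccccc1
Why: Williamson etherification takes the acidic 7-OH first and the hydrogen-bonded 5-OH on heating with excess halide, which removes the keto-phenol chelating site before the palladium-catalysed steps.

Step 10
Reactants: 16 5,7-bis(benzyloxy)-2-{4-[2-(benzyloxy)-5-bromophenoxy]phenyl}-4H-chromen-4-one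
Product: 17 5,7-bis(benzyloxy)-2-{4-[2-(benzyloxy)-5-(4,4,5,5-tetramethyl-1,3,2-dioxaborolan-2-yl)phenoxy]phenyl}-4H-chromen-4-one
Conditions: B2pin2, PdCl2(dppf) (cat.), KOAc, 1,4-dioxane, 90 °C
Reagents that add atoms: bis(pinacolato)diboron, CC1(C)OB(B2OC(C)(C)C(C)(C)O2)OC1(C)C
Why: Miyaura borylation (oxidative addition of the aryl bromide to zerovalent palladium, acetate-assisted transmetalation with the diboron, reductive elimination) tolerates the flavone and the benzyl ethers.

Step 11
Reactants: 17 5,7-bis(benzyloxy)-2-{4-[2-(benzyloxy)-5-(4,4,5,5-tetramethyl-1,3,2-dioxaborolan-2-yl)phenoxy]phenyl}-4H-chromen-4-one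
Product: 18 (4-(benzyloxy)-3-{4-[5,7-bis(benzyloxy)-4-oxo-4H-chromen-2-yl]phenoxy}phenyl)boronic acid
Conditions: NaIO4, NH4OAc, acetone/H2O, rt
Reagents that add atoms: water, O
Why: Periodate cleaves the pinacol released in the hydrolysis equilibrium (glycol cleavage) and so drives the ester to the free boronic acid needed for transmetalation to a cationic palladium catalyst.

Step 12
Reactants: 19 2',6'-dihydroxy-4'-methoxyacetophenone
Product: 20 1-[2-(benzyloxy)-6-hydroxy-4-methoxyphenyl]ethan-1-one
Conditions: BnBr (1 equiv), K2CO3, acetone, reflux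
Reagents that add atoms: benzyl bromide, BrCc1ccccc1
Why: Williamson mono-etherification stops after one benzyl group because the remaining hydroxyl is locked in a hydrogen bond to the ketone and is far less nucleophilic.

Step 13
Reactants: 20 1-[2-(benzyloxy)-6-hydroxy-4-methoxyphenyl]ethan-1-one
Product: 22 5-(benzyloxy)-7-methoxy-4H-chromen-4-one, via dimethylamino enaminone 21 (not isolated)
Conditions: Me2NCH(OMe)2, toluene, 100 °C; then 2 M aq. HCl, CH2Cl2, rt
Reagents that add atoms: N,N-dimethylformamide dimethyl acetal, COC(OC)N(C)C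
Why: Condensation of the acetyl methyl group with the formamide acetal gives the enaminone, and acid then promotes addition of the phenol and loss of dimethylamine (the standard enaminone route to chromones).

Step 14
Reactants: 18 (4-(benzyloxy)-3-{4-[5,7-bis(benzyloxy)-4-oxo-4H-chromen-2-yl]phenoxy}phenyl)boronic acid; 22 5-(benzyloxy)-7-methoxy-4H-chromen-4-one (1.5 equiv)
Product: 23 (2S)-5-(benzyloxy)-2-[4-(benzyloxy)-3-{4-[5,7-bis(benzyloxy)-4-oxo-4H-chromen-2-yl]phenoxy}phenyl]-7-methoxy-2,3-dihydro-4H-chromen-4-one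
Conditions: Pd(OCOCF3)2 (cat.), (R)-t-BuPyOx [(R)-4-tert-butyl-2-(pyridin-2-yl)-4,5-dihydrooxazole] (cat.), NH4PF6, H2O, ClCH2CH2Cl, 60 °C
Reagents that add atoms: none
Why: In this asymmetric conjugate addition of an arylboronic acid to a chromone, the aryl group passes to cationic divalent palladium and the chromone C2=C3 bond inserts into the aryl–palladium bond on the face left open by the tert-butyl group of the (R)-ligand, which sets C2 as S; water then protonates the palladium enolate, the 2-aryl-substituted enone of the flavone is too hindered to compete, and the base-free medium prevents ring-opening racemisation.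

Step 15
Reactants: 23 (2S)-5-(benzyloxy)-2-[4-(benzyloxy)-3-{4-[5,7-bis(benzyloxy)-4-oxo-4H-chromen-2-yl]phenoxy}phenyl]-7-methoxy-2,3-dihydro-4H-chromen-4-one
Product: 24 (2S)-2-{3-[4-(5,7-dihydroxy-4-oxo-4H-chromen-2-yl)phenoxy]-4-hydroxyphenyl}-5-hydroxy-7-methoxy-2,3-dihydro-4H-chromen-4-one
Conditions: H2 (1 atm), 10% Pd/C, THF/MeOH, rt
Reagents that add atoms: none
Why: Hydrogenolysis of the four aryl benzyl ethers under neutral conditions should leave the conjugated flavone double bond, both aryl ketones and the 7-methyl ether intact, and without base the flavanone ring cannot open, so the C2 configuration is retained.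

**Compound list**
1 | 5-bromosalicylaldehyde (5-bromo-2-hydroxybenzaldehyde) | O=Cc1cc(Br)ccc1O | starting material
2 | 2-(benzyloxy)-5-bromobenzaldehyde | O=Cc1cc(Br)ccc1OCc1ccccc1 | intermediate
3 | 2-(benzyloxy)-5-bromophenyl formate (formed in the flask, not isolated) | O=COc1cc(Br)ccc1OCc1ccccc1 | intermediate
4 | 2-(benzyloxy)-5-bromophenol | Oc1cc(Br)ccc1OCc1ccccc1 | intermediate
5 | 4-fluorobenzaldehyde | O=Cc1ccc(F)cc1 | starting material
6 | 4-[2-(benzyloxy)-5-bromophenoxy]benzaldehyde | O=Cc1ccc(Oc2cc(Br)ccc2OCc2ccccc2)cc1 | intermediate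
7 | diethyl {2-[methoxy(methyl)amino]-2-oxoethyl}phosphonate | CCOP(=O)(CC(=O)N(C)OC)OCC | starting material
8 | (E)-3-{4-[2-(benzyloxy)-5-bromophenoxy]phenyl}-N-methoxy-N-methylprop-2-enamide | CON(C)C(=O)/C=C/c1ccc(Oc2cc(Br)ccc2OCc2ccccc2)cc1 | intermediate
9 | triacetic acid lactone (4-hydroxy-6-methyl-2H-pyran-2-one) | Cc1cc(O)cc(=O)o1 | starting material
10 | methyl 3,5-dioxohexanoate | COC(=O)CC(=O)CC(C)=O | intermediate
11 | trilithium trianion of methyl 3,5-dioxohexanoate (formed in the flask, not isolated) | [Li+].[Li+].[Li+].COC(=O)[CH-]C(=O)[CH-]C(=O)[CH2-] | intermediate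
12 | methyl (E)-9-{4-[2-(benzyloxy)-5-bromophenoxy]phenyl}-3,5,7-trioxonon-8-enoate | COC(=O)CC(=O)CC(=O)CC(=O)/C=C/c1ccc(Oc2cc(Br)ccc2OCc2ccccc2)cc1 | intermediate
13 | (E)-3-{4-[2-(benzyloxy)-5-bromophenoxy]phenyl}-1-(2,4,6-trihydroxyphenyl)prop-2-en-1-one (2',4',6'-trihydroxychalcone) | O=C(/C=C/c1ccc(Oc2cc(Br)ccc2OCc2ccccc2)cc1)c1c(O)cc(O)cc1O | intermediate
14 | racemic 2-{4-[2-(benzyloxy)-5-bromophenoxy]phenyl}-5,7-dihydroxy-2,3-dihydro-4H-chromen-4-one (formed in the flask, not isolated) | O=C1CC(c2ccc(Oc3cc(Br)ccc3OCc3ccccc3)cc2)Oc2cc(O)cc(O)c21 | intermediate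
15 | 2-{4-[2-(benzyloxy)-5-bromophenoxy]phenyl}-5,7-dihydroxy-4H-chromen-4-one | O=c1cc(-c2ccc(Oc3cc(Br)ccc3OCc3ccccc3)cc2)oc2cc(O)cc(O)c12 | intermediate
16 | 5,7-bis(benzyloxy)-2-{4-[2-(benzyloxy)-5-bromophenoxy]phenyl}-4H-chromen-4-one | O=c1cc(-c2ccc(Oc3cc(Br)ccc3OCc3ccccc3)cc2)oc2cc(OCc3ccccc3)cc(OCc3ccccc3)c12 | intermediate
17 | 5,7-bis(benzyloxy)-2-{4-[2-(benzyloxy)-5-(4,4,5,5-tetramethyl-1,3,2-dioxaborolan-2-yl)phenoxy]phenyl}-4H-chromen-4-one | O=c1cc(-c2ccc(Oc3cc(B4OC(C)(C)C(C)(C)O4)ccc3OCc3ccccc3)cc2)oc2cc(OCc3ccccc3)cc(OCc3ccccc3)c12 | intermediate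
18 | (4-(benzyloxy)-3-{4-[5,7-bis(benzyloxy)-4-oxo-4H-chromen-2-yl]phenoxy}phenyl)boronic acid | O=c1cc(-c2ccc(Oc3cc(B(O)O)ccc3OCc3ccccc3)cc2)oc2cc(OCc3ccccc3)cc(OCc3ccccc3)c12 | intermediate
19 | 2',6'-dihydroxy-4'-methoxyacetophenone | CC(=O)c1c(O)cc(OC)cc1O | starting material
20 | 1-[2-(benzyloxy)-6-hydroxy-4-methoxyphenyl]ethan-1-one | CC(=O)c1c(O)cc(OC)cc1OCc1ccccc1 | intermediate
21 | (E)-1-[2-(benzyloxy)-6-hydroxy-4-methoxyphenyl]-3-(dimethylamino)prop-2-en-1-one (formed in the flask, not isolated) | CN(C)/C=C/C(=O)c1c(O)cc(OC)cc1OCc1ccccc1 | intermediate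
22 | 5-(benzyloxy)-7-methoxy-4H-chromen-4-one | COc1cc(OCc2ccccc2)c2c(=O)ccoc2c1 | intermediate
23 | (2S)-5-(benzyloxy)-2-[4-(benzyloxy)-3-{4-[5,7-bis(benzyloxy)-4-oxo-4H-chromen-2-yl]phenoxy}phenyl]-7-methoxy-2,3-dihydro-4H-chromen-4-one | COc1cc(OCc6ccccc6)c2c(c1)O[C@H](c1ccc(OCc6ccccc6)c(Oc3ccc(-c4cc(=O)c5c(OCc6ccccc6)cc(OCc6ccccc6)cc5o4)cc3)c1)CC2=O | intermediate
24 | (2S)-2-{3-[4-(5,7-dihydroxy-4-oxo-4H-chromen-2-yl)phenoxy]-4-hydroxyphenyl}-5-hydroxy-7-methoxy-2,3-dihydro-4H-chromen-4-one (CNP0145819.1) | COc1cc(O)c2c(c1)O[C@H](c1ccc(O)c(Oc3ccc(-c4cc(=O)c5c(O)cc(O)cc5o4)cc3)c1)CC2=O | target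

**Step count**
Total: 15 steps. Longest linear sequence: 12 steps (steps 1–4, 6–11, 14, 15). Step 5 and steps 12–13 are side branches.

**Steps most likely to fail, with fallbacks**

Step 6. The strongly basic trianion may add in conjugate fashion to the unsaturated amide or degrade the Weinreb amide, and the labile triketo ester may dehydrate to a 4-pyranone during acidic work-up and isolation. The fallback sets out from amide 8 and triacetic acid lactone 9. The dianion of 9 (2 equiv LiN(iPr)2, THF, −78 °C), which is less basic, is acylated at its 6-methyl carbon by 8 to give the stable pyranone 6-[(E)-4-{4-[2-(benzyloxy)-5-bromophenoxy]phenyl}-2-oxobut-3-en-1-yl]-4-hydroxy-2H-pyran-2-one F1, a lactone-masked form of the triketo ester. Exposure of F1 to Mg(OMe)2 in methanol opens the lactone to 12 in the flask and carries it through the Claisen closure, so the route is rejoined at 13 without handling free 12.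

Step 7. Aldol closure of C2 onto the C7 ketone (giving a resorcylate-type stilbene), or premature oxa-Michael closure and decomposition of the free trihydroxychalcone, may outrun the Claisen mode. The fallback sets out from aldehyde 6 and builds the ring A pattern from a preformed aromatic ring. Claisen–Schmidt condensation of 6 with 2',4'-bis(benzyloxy)-6'-hydroxyacetophenone F2, a purchasable building block (KOH, EtOH/THF, rt), should give (E)-1-[2,4-bis(benzyloxy)-6-hydroxyphenyl]-3-{4-[2-(benzyloxy)-5-bromophenoxy]phenyl}prop-2-en-1-one F3. Iodine-catalysed oxidative cyclisation of F3 in DMSO at 120 °C gives the dibenzylated flavone directly, and the route is rejoined at 16.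

Step 14. Migratory insertion into the electron-rich 5,7-dioxygenated chromone may be slow, so that protodeboronation of the valuable boronic acid dominates, or facial discrimination may be insufficient. The fallback sets out from bromide 16 and forms the flavanone by ring closure followed by resolution.
- Reductive carbonylation of 16 (Pd(OAc)2, di(1-adamantyl)-n-butylphosphine, CO/H2, TMEDA, toluene, 100 °C) should give 4-(benzyloxy)-3-{4-[5,7-bis(benzyloxy)-4-oxo-4H-chromen-2-yl]phenoxy}benzaldehyde F4.
- Claisen–Schmidt condensation of F4 with acetophenone 20 (KOH, EtOH/THF, rt) should give the 2'-hydroxychalcone (E)-1-[2-(benzyloxy)-6-hydroxy-4-methoxyphenyl]-3-[4-(benzyloxy)-3-{4-[5,7-bis(benzyloxy)-4-oxo-4H-chromen-2-yl]phenoxy}phenyl]prop-2-en-1-one F5.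
- NaOAc in refluxing ethanol closes F5 to the racemic flavanone 5-(benzyloxy)-2-[4-(benzyloxy)-3-{4-[5,7-bis(benzyloxy)-4-oxo-4H-chromen-2-yl]phenoxy}phenyl]-7-methoxy-2,3-dihydro-4H-chromen-4-one F6.
- Preparative chromatography on a polysaccharide chiral stationary phase separates the (2S)-enantiomer, and the route is rejoined at 23. The (2R)-enantiomer is re-equilibrated through F5 with NaOAc and recycled.

**Further compounds**
F1 | step 6 | 6-[(E)-4-{4-[2-(benzyloxy)-5-bromophenoxy]phenyl}-2-oxobut-3-en-1-yl]-4-hydroxy-2H-pyran-2-one | O=C(Cc1cc(O)cc(=O)o1)/C=C/c1ccc(Oc2cc(Br)ccc2OCc2ccccc2)cc1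
F2 | step 7 | 2',4'-bis(benzyloxy)-6'-hydroxyacetophenone (purchased partner) | CC(=O)c1c(O)cc(OCc2ccccc2)cc1OCc1ccccc1
F3 | step 7 | (E)-1-[2,4-bis(benzyloxy)-6-hydroxyphenyl]-3-{4-[2-(benzyloxy)-5-bromophenoxy]phenyl}prop-2-en-1-one | O=C(/C=C/c1ccc(Oc2cc(Br)ccc2OCc2ccccc2)cc1)c1c(O)cc(OCc2ccccc2)cc1OCc1ccccc1
F4 | step 14 | 4-(benzyloxy)-3-{4-[5,7-bis(benzyloxy)-4-oxo-4H-chromen-2-yl]phenoxy}benzaldehyde | O=Cc1ccc(OCc2ccccc2)c(Oc2ccc(-c3cc(=O)c4c(OCc5ccccc5)cc(OCc5ccccc5)cc4o3)cc2)c1
F5 | step 14 | (E)-1-[2-(benzyloxy)-6-hydroxy-4-methoxyphenyl]-3-[4-(benzyloxy)-3-{4-[5,7-bis(benzyloxy)-4-oxo-4H-chromen-2-yl]phenoxy}phenyl]prop-2-en-1-one | COc1cc(O)c(C(=O)/C=C/c2ccc(OCc3ccccc3)c(Oc3ccc(-c4cc(=O)c5c(OCc6ccccc6)cc(OCc6ccccc6)cc5o4)cc3)c2)c(OCc2ccccc2)c1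
F6 | step 14 | racemic 5-(benzyloxy)-2-[4-(benzyloxy)-3-{4-[5,7-bis(benzyloxy)-4-oxo-4H-chromen-2-yl]phenoxy}phenyl]-7-methoxy-2,3-dihydro-4H-chromen-4-one | COc1cc(OCc6ccccc6)c2c(c1)OC(c1ccc(OCc6ccccc6)c(Oc3ccc(-c4cc(=O)c5c(OCc6ccccc6)cc(OCc6ccccc6)cc5o4)cc3)c1)CC2=O
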